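**Strategy.** Everything rests on closing ring B at C5–C6: a four-carbon chain hanging from quaternary C10 of a carvone-derived ring A enone is cyclised, through lithium–iodine exchange, onto the C5 carbonyl. The step exploits C5 as a carbonyl carbon flanked by C10 and by the C3=C4 alkene (C4 methyl) of ring A: it forms the ring and a cis-fused tertiary allylic C5–O, which palladium-catalysed formate hydrogenolysis then replaces by hydrogen with inversion, giving the trans ring fusion with C3=C4 kept. Carvone's single stereocentre sets C10 and is then excised; C1, C2, C5, C7 and C9 follow by substrate control. The cyclisation precursor is an iodobutyl cyclohexenone acetonide.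

Key step: step 8

Remark on notation: the eudesmane numbering of the target is used for all intermediates (ring A = C1–C5 and C10, ring B = C5–C10, C14 = the CH2O carbon on C10, C15 = the methyl on C4); β is the face of C14, α the opposite face; the target is (1R,2S,5R,7S,9S,10S).

Assumption: the aldol adduct of step 2 is written as its expected major C9 epimer; the other epimer serves equally, because C9 becomes a ketone in step 11.

Step 1
Reactants: 1 (S)-(+)-carvone; 2 (triisopropylsiloxy)methyl chloride
Product: 4 6-[(triisopropylsiloxy)methyl]carvone (CH2OSi trans to isopropenyl), via kinetic lithium dienolate of carvone 3 (not isolated)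
Conditions: LDA (1.1 equiv), THF, −78 °C; then 2, DMPU, −78 to −20 °C
Reagents that add atoms: none
Why: Kinetic deprotonation at the α′-carbon (C10) gives the cross-conjugated lithium dienolate, which is C-alkylated by the α-chloro ether (enolate alkylation) mainly anti to the neighbouring isopropenyl group, a configuration that the next enolisation erases.

Step 2
Reactants: 4 6-[(triisopropylsiloxy)methyl]carvone; 5 4-bromobutanal
Product: 7 C10-quaternary aldol adduct (4-bromo-1-hydroxybutyl chain α; CH2OSi β), via tetrasubstituted lithium enolate 6 (not isolated)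
Conditions: LDA (1.1 equiv), THF, −78 °C; then 5, −78 °C, 20 min; AcOH quench at −78 °C
Reagents that add atoms: none
Why: The tetrasubstituted lithium enolate adds to the aldehyde (directed aldol addition through a closed six-membered chair transition state) on the face anti to the adjacent C1 isopropenyl group, which fixes quaternary C10 with C14 cis and the new chain trans to that group, while the carbinol configuration does not matter because C9 is oxidised later.

Step 3
Reactants: 7 C10-quaternary aldol adduct
Product: 8 9-O-triethylsilyl ether of the aldol adduct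
Conditions: Et3SiOTf, 2,6-lutidine, CH2Cl2, −78 to 0 °C
Reagents that add atoms: triethylsilyl trifluoromethanesulfonate, CC[Si](CC)(CC)OS(=O)(=O)C(F)(F)F
Why: O-Silylation of the hindered secondary alcohol with the silyl triflate blocks retro-aldol cleavage and etherification onto the bromide in later basic steps and adds bulk on the α face of C10.

Step 4
Reactants: 8 9-O-triethylsilyl ether of the aldol adduct
Product: 10 ring A cyclohexa-2,4-dienone (C5=O; C3=C4; C1=C2), via α-methoxy hydroperoxide 9 (not isolated)
Conditions: O3, CH2Cl2/MeOH 1:1, −78 °C (Sudan Red 7B end point); then FeSO4·7H2O (1.5 equiv), Cu(OAc)2·H2O (1.2 equiv), −20 °C to rt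
Reagents that add atoms: none
Why: Ozone cleaves only the electron-rich isopropenyl alkene to an α-methoxy hydroperoxide, ferrous ion turns it into an alkoxy radical that loses methyl acetate by β-scission, and the C1 radical is oxidised by Cu(OAc)2 to the C1=C2 alkene (dealkenylative radical fragmentation), the only elimination possible next to quaternary C10, so the carvone stereocentre is excised after it has set C10.

Step 5
Reactants: 10 ring A cyclohexa-2,4-dienone
Product: 11 1β,2β-diol enone
Conditions: OsO4 (2 mol %), N-methylmorpholine N-oxide (1.5 equiv), acetone/H2O 5:1, 0 °C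
Reagents that add atoms: osmium tetroxide (catalytic oxygen carrier), O=[Os](=O)(=O)=O; N-methylmorpholine N-oxide, C[N+]1([O-])CCOCC1; water, O
Why: Catalytic osmium tetroxide cis-dihydroxylation takes place at the more electron-rich γ,δ-alkene C1=C2 of the planar dienone, from the face of the small CH2OSi group and anti to the α-branched silyloxybutyl substituent on C10, which sets the cis-1β,2β-diol from C10.

Step 6
Reactants: 11 1β,2β-diol enone
Product: 12 1β,2β-O-isopropylidene acetal (bromide)
Conditions: 2,2-dimethoxypropane, PPTS (cat.), CH2Cl2, rt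
Reagents that add atoms: 2,2-dimethoxypropane, COC(C)(C)OC
Why: Acid-catalysed transacetalisation closes the cis-diol into an isopropylidene acetal, which masks both hydroxyls against the organolithium and keeps the C2 oxygen from acting as a leaving group in the allylic chemistry.

Step 7
Reactants: 12 1β,2β-O-isopropylidene acetal (bromide)
Product: 13 primary iodide
Conditions: NaI (5 equiv), acetone, 56 °C
Reagents that add atoms: sodium iodide, [Na+].[I-]
Why: The Finkelstein reaction, driven by precipitation of NaBr, gives the primary iodide needed for fast lithium–iodine exchange.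

Step 8
Reactants: 13 primary iodide
Product: 16 cis-fused tertiary allylic methyl carbonate, via primary alkyllithium 14 (not isolated), via lithium tertiary alkoxide 15 (not isolated)
Conditions: t-BuLi (2.2 equiv), Et2O/pentane 3:2, −78 °C; then ClCO2Me, −78 to 0 °C
Reagents that add atoms: methyl chloroformate, COC(Cl)=O
Why: tert-Butyllithium undergoes lithium–iodine exchange with the primary iodide faster than it adds to the ketone, and the primary alkyllithium then attacks the C5 carbonyl within the molecule; the lithium alkoxide is captured as its methyl carbonate. The closest known reaction type is the intramolecular Barbier-type (anionic) carbonyl cyclisation initiated by halogen–metal exchange. Ring B is closed in the 6-exo-trig mode by forming C5–C6. The only new stereocentre, C5, is controlled by the tether: the chain is held on the α face of C10, so C6 reaches the α face of the nearly planar enone carbonyl through a chair-like six-membered transition state and the oxygen is pushed to the β face, cis to C14, whereas delivery to the opposite face would need a strained trans-bridged geometry. The step needs 1,2- rather than 1,4-addition and no enolisation: C3 is out of reach of a four-carbon tether, C10 is quaternary, and the diol is locked as the acetonide. The β-oriented carbonate at the ring-fusion carbon is the leaving group that step 9 replaces by hydrogen with inversion.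

Step 9
Reactants: 16 cis-fused tertiary allylic methyl carbonate
Product: 17 trans-fused bicycle (5α-H; C3=C4)
Conditions: Pd(OAc)2 (5 mol %), PBu3 (20 mol %), HCOOH (3 equiv), Et3N (3 equiv), THF, 40 °C
Reagents that add atoms: none
Why: Zerovalent palladium ionises the tertiary allylic carbonate with inversion to an α-face π-allyl complex over C3–C4–C5, and hydride formed from formate passes from palladium to the more substituted terminus C5 (Tsuji–Trost-type formate hydrogenolysis), so H-5 enters α, anti to C14, giving the trans ring fusion with C3=C4 retained.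

Step 10
Reactants: 17 trans-fused bicycle
Product: 18 9α-alcohol
Conditions: HF·pyridine, pyridine, THF, 0 °C
Reagents that add atoms: none
Why: Buffered fluoride desilylation cleaves the triethylsilyl ether much faster than the primary triisopropylsilyl ether and leaves the acetonide untouched.

Step 11
Reactants: 18 9α-alcohol
Product: 20 7-en-9-one, via saturated C9 ketone 19 (not isolated)
Conditions: IBX (4 equiv), DMSO/fluorobenzene 1:2, 75 °C
Reagents that add atoms: none
Why: IBX oxidises the alcohol to the C9 ketone and then dehydrogenates it through its enol (IBX ketone dehydrogenation) on the only enolisable side, C8, giving the C7=C8 enone.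

Step 12
Reactants: 20 7-en-9-one; 21 isopropenylmagnesium bromide
Product: 23 7α-isopropenyl 9-ketone, via trimethylsilyl enol ether 22 (not isolated)
Conditions: 21 (3 equiv), CuBr·SMe2 (20 mol %), Me3SiCl (3 equiv), THF, −78 °C; then aq. citric acid, 0 °C
Reagents that add atoms: none
Why: Copper-catalysed, silyl-chloride-accelerated conjugate addition of the Grignard reagent to the cyclohexenone proceeds by the stereoelectronically preferred axial attack at C7, which in the trans-fused half-chair is the α face, so the axial 7α-isopropenyl group is set from the ring fusion, and mild acid releases the ketone from the silyl enol ether.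

Step 13
Reactants: 23 7α-isopropenyl 9-ketone
Product: 24 7α-isopropenyl 9α-alcohol
Conditions: LiBH(s-Bu)3, THF, −78 to −40 °C; then H2O
Reagents that add atoms: none
Why: The bulky trialkylborohydride reduces the ketone by equatorial attack from the β direction, the axial α trajectory being blocked by the syn-axial 7α-isopropenyl group and H-5, so the axial 9α-alcohol results.

Step 14
Reactants: 24 7α-isopropenyl 9α-alcohol
Product: 25 1β,2β,9α-triol
Conditions: AcOH/H2O 4:1, 40 °C
Reagents that add atoms: none
Why: Mild aqueous acid hydrolyses the isopropylidene acetal while the primary triisopropylsilyl ether and both alkenes survive.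

Step 15
Reactants: 25 1β,2β,9α-triol; 26 3-methylbut-2-enoyl chloride
Product: 28 1β-O-(3-methylbut-2-enoyl) 2β,9α-diol, via dibutylstannylene acetal 27 (not isolated)
Conditions: Bu2SnO (1.05 equiv), toluene, reflux with removal of water; then 26 (1.05 equiv), toluene, 0 °C
Reagents that add atoms: none
Why: The cis-1,2-diol forms a five-membered stannylene acetal whose equatorial O1 is the more nucleophilic oxygen, so the acid chloride acylates O1 selectively (tin-acetal-mediated regioselective acylation) without added base, which also avoids deconjugation of the acyl group, while the hindered axial 9-OH stays free.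

Step 16
Reactants: 28 1β-O-(3-methylbut-2-enoyl) 2β,9α-diol
Product: 29 2β,9α-diacetate 14-O-triisopropylsilyl ether
Conditions: Ac2O, DMAP, Et3N, CH2Cl2, 40 °C
Reagents that add atoms: acetic anhydride, CC(=O)OC(C)=O
Why: DMAP-catalysed acylation under forcing conditions esterifies the allylic axial 2-OH and the hindered axial 9-OH in one operation.

Step 17
Reactants: 29 2β,9α-diacetate 14-O-triisopropylsilyl ether
Product: 30 CNP0320218.1 (target)
Conditions: HF·pyridine, pyridine, THF, 25 °C
Reagents that add atoms: none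
Why: Fluoride desilylation under mildly acidic conditions frees the C14 primary alcohol without acyl migration from the neighbouring esters.

**Compound list**

1 | (S)-(+)-carvone, (5S)-2-methyl-5-(prop-1-en-2-yl)cyclohex-2-en-1-one | CC1=CC[C@@H](CC1=O)C(C)=C | starting material
2 | (triisopropylsiloxy)methyl chloride | ClCO[Si](C(C)C)(C(C)C)C(C)C | starting material
3 | kinetic lithium dienolate of carvone (not isolated) | CC1=CC[C@@H](C=C1O[Li])C(C)=C | intermediate
4 | 6-[(triisopropylsiloxy)methyl]carvone, CH2OSi(i-Pr)3 on C10 trans to the isopropenyl group on C1 | CC(C)[Si](C(C)C)(C(C)C)OC[C@H]1C(=O)C(C)=CC[C@@H]1C(C)=C | intermediate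
5 | 4-bromobutanal | BrCCCC=O | starting material
6 | tetrasubstituted lithium enolate of 4 (not isolated) | [Li]OC1=C(CO[Si](C(C)C)(C(C)C)C(C)C)[C@@H](C(C)=C)CC=C1C | intermediate
7 | aldol adduct: ring A enone (C5=O, C3=C4, 4-methyl, 1β-isopropenyl) with quaternary C10 carrying CH2OSi(i-Pr)3 (β) and a 4-bromo-1-hydroxybutyl chain (α); C9 carbinol configured as in the target | BrCCC[C@H](O)[C@@]1(CO[Si](C(C)C)(C(C)C)C(C)C)C(=O)C(C)=CC[C@@H]1C(C)=C | intermediate
8 | 9-O-triethylsilyl ether of 7 | BrCCC[C@H](O[Si](CC)(CC)CC)[C@@]1(CO[Si](C(C)C)(C(C)C)C(C)C)C(=O)C(C)=CC[C@@H]1C(C)=C | intermediate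
9 | α-methoxy hydroperoxide: 8 with C(CH3)(OCH3)OOH on C1 in place of isopropenyl (not isolated; peroxy carbon unassigned) | BrCCC[C@H](O[Si](CC)(CC)CC)[C@@]1(CO[Si](C(C)C)(C(C)C)C(C)C)C(=O)C(C)=CC[C@@H]1C(C)(OC)OO | intermediate
10 | 6,6-disubstituted 2-methylcyclohexa-2,4-dien-1-one: C5 ketone, C3=C4 and C1=C2; C10 with CH2OSi(i-Pr)3 β and the 4-bromo-1-(triethylsilyloxy)butyl chain α | BrCCC[C@H](O[Si](CC)(CC)CC)[C@@]1(CO[Si](C(C)C)(C(C)C)C(C)C)C(=O)C(C)=CC=C1 | intermediate
11 | 1β,2β-diol enone (cis-diol cis to C14; C5 ketone, C3=C4) | BrCCC[C@H](O[Si](CC)(CC)CC)[C@@]1(CO[Si](C(C)C)(C(C)C)C(C)C)C(=O)C(C)=C[C@H](O)[C@@H]1O | intermediate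
12 | 1β,2β-O-isopropylidene acetal of 11 (primary bromide) | BrCCC[C@H](O[Si](CC)(CC)CC)[C@@]1(CO[Si](C(C)C)(C(C)C)C(C)C)C(=O)C(C)=C[C@H]2[C@@H]1OC(C)(C)O2 | intermediate
13 | corresponding primary iodide | ICCC[C@H](O[Si](CC)(CC)CC)[C@@]1(CO[Si](C(C)C)(C(C)C)C(C)C)C(=O)C(C)=C[C@H]2[C@@H]1OC(C)(C)O2 | intermediate
14 | primary alkyllithium from 13 (not isolated) | [Li]CCC[C@H](O[Si](CC)(CC)CC)[C@@]1(CO[Si](C(C)C)(C(C)C)C(C)C)C(=O)C(C)=C[C@H]2[C@@H]1OC(C)(C)O2 | intermediate
15 | cis-fused lithium tertiary alkoxide (C5–OLi β, C6 α) (not isolated) | C1C[C@H](O[Si](CC)(CC)CC)[C@@]2(CO[Si](C(C)C)(C(C)C)C(C)C)[C@](C1)(O[Li])C(C)=C[C@H]3[C@@H]2OC(C)(C)O3 | intermediate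
16 | cis-fused tertiary allylic methyl carbonate: C5–OCO2CH3 β, C3=C4, 1β,2β-acetonide, 9α-OSiEt3, 14-OSi(i-Pr)3 | C1C[C@H](O[Si](CC)(CC)CC)[C@@]2(CO[Si](C(C)C)(C(C)C)C(C)C)[C@](C1)(OC(=O)OC)C(C)=C[C@H]3[C@@H]2OC(C)(C)O3 | intermediate
17 | trans-fused bicycle: 5α-H, C3=C4, 1β,2β-acetonide, 9α-OSiEt3, 14-OSi(i-Pr)3; C6, C7, C8 are CH2 | C1C[C@H](O[Si](CC)(CC)CC)[C@@]2(CO[Si](C(C)C)(C(C)C)C(C)C)[C@H](C1)C(C)=C[C@H]3[C@@H]2OC(C)(C)O3 | intermediate
18 | 9α-alcohol from 17 | C1C[C@H](O)[C@@]2(CO[Si](C(C)C)(C(C)C)C(C)C)[C@H](C1)C(C)=C[C@H]3[C@@H]2OC(C)(C)O3 | intermediate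
19 | saturated 9-ketone (not isolated) | C1CC(=O)[C@@]2(CO[Si](C(C)C)(C(C)C)C(C)C)[C@H](C1)C(C)=C[C@H]3[C@@H]2OC(C)(C)O3 | intermediate
20 | 7-en-9-one (C7=C8, C9=O) | C1=CC(=O)[C@@]2(CO[Si](C(C)C)(C(C)C)C(C)C)[C@H](C1)C(C)=C[C@H]3[C@@H]2OC(C)(C)O3 | intermediate
21 | isopropenylmagnesium bromide | C=C(C)[Mg]Br | starting material
22 | trimethylsilyl enol ether (C8=C9–OSiMe3) bearing 7α-isopropenyl (not isolated) | C=C(C)[C@@H]1C=C(O[Si](C)(C)C)[C@@]2(CO[Si](C(C)C)(C(C)C)C(C)C)[C@H](C1)C(C)=C[C@H]3[C@@H]2OC(C)(C)O3 | intermediate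
23 | 7α-isopropenyl 9-ketone | C=C(C)[C@@H]1CC(=O)[C@@]2(CO[Si](C(C)C)(C(C)C)C(C)C)[C@H](C1)C(C)=C[C@H]3[C@@H]2OC(C)(C)O3 | intermediate
24 | 7α-isopropenyl 9α-alcohol (axial OH), 1β,2β-acetonide | C=C(C)[C@@H]1C[C@H](O)[C@@]2(CO[Si](C(C)C)(C(C)C)C(C)C)[C@H](C1)C(C)=C[C@H]3[C@@H]2OC(C)(C)O3 | intermediate
25 | 1β,2β,9α-triol, 14-O-triisopropylsilyl ether | C=C(C)[C@@H]1C[C@H](O)[C@@]2(CO[Si](C(C)C)(C(C)C)C(C)C)[C@H](C1)C(C)=C[C@H](O)[C@@H]2O | intermediate
26 | 3-methylbut-2-enoyl chloride (senecioyl chloride) | CC(C)=CC(Cl)=O | starting material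
27 | 1,2-O-dibutylstannylene acetal of 25 (not isolated) | C=C(C)[C@@H]1C[C@H](O)[C@@]2(CO[Si](C(C)C)(C(C)C)C(C)C)[C@H](C1)C(C)=C[C@H]3[C@@H]2O[Sn](CCCC)(CCCC)O3 | intermediate
28 | 1β-O-(3-methylbut-2-enoyl) 2β,9α-diol, 14-O-triisopropylsilyl ether | C=C(C)[C@@H]1C[C@H](O)[C@@]2(CO[Si](C(C)C)(C(C)C)C(C)C)[C@H](C1)C(C)=C[C@H](O)[C@@H]2OC(=O)C=C(C)C | intermediate
29 | 1β-O-(3-methylbut-2-enoyl) 2β,9α-diacetate 14-O-triisopropylsilyl ether | C=C(C)[C@@H]1C[C@H](OC(C)=O)[C@@]2(CO[Si](C(C)C)(C(C)C)C(C)C)[C@H](C1)C(C)=C[C@H](OC(C)=O)[C@@H]2OC(=O)C=C(C)C | intermediate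
30 | CNP0320218.1: (1R,2S,5R,7S,9S,10S)-2,9-diacetoxy-14-hydroxy-1-(3-methylbut-2-enoyloxy)eudesma-3,11-diene | C=C(C)[C@@H]1C[C@H](OC(C)=O)[C@@]2(CO)[C@H](C1)C(C)=C[C@H](OC(C)=O)[C@@H]2OC(=O)C=C(C)C | target

**Step count.** Total: 17 steps. Longest linear sequence: 17 steps, from (S)-carvone 1 to 30.

**Steps most likely to fail**

Step 8. The carbonyl addition may lose facial selectivity, or the labile tertiary carbonate may ionise on handling. Both C5 epimers would then enter a stereospecific hydrogenolysis and the ring fusion would be scrambled. The fallback makes the ring fusion independent of the C5 carbinol configuration. It sets out from alkoxide 15, formed as in step 8 but quenched with water, to give the tertiary allylic alcohol F1 as any mixture of C5 epimers. Pyridinium chlorochromate (C5H5NH[CrO3Cl]) in CH2Cl2 effects the Babler–Dauben oxidative 1,3-transposition to the 4-en-3-one F2, in which C5 is trigonal. Luche reduction (NaBH4, CeCl3·7H2O, MeOH, −78 °C) from the α face, anti to the β-acetonide, gives the 3β-allylic alcohol F3. Formic acetic anhydride and pyridine give the 3β-formate F4. Pd(OAc)2 and PBu3 in dioxane then ionise the formate to the same α-face π-allyl complex, and hydride is delivered to C5 from palladium, which returns the route to 17.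

Step 4. The radical fragmentation may be diverted: the secondary C1 radical can be reduced, or can add to the neighbouring enone, before the cupric salt oxidises it to the alkene. The fallback replaces the radical pathway by an ionic one and sets out from 8. Ozonolysis in CH2Cl2/MeOH gives hydroperoxide 9 as before. Ac2O, Et3N and DMAP convert it into the peroxyacetate F5, which undergoes Criegee rearrangement with retention to the C1 β-acetate F6. DBU in THF at rt then removes the γ-proton at C2 and expels acetate from C1 (vinylogous E1cB elimination), which gives dienone 10.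

Step 15. The tin-mediated acylation may not discriminate between O1 and O2, or the acyl group may migrate between the cis oxygens. The fallback fixes the regiochemistry by the stereoelectronics of orthoester opening and sets out from triol 25. Trimethyl orthoacetate and camphorsulfonic acid (cat.) in CH2Cl2 give the cyclic 1,2-orthoacetate F7. Aqueous acetic acid opens it to the ester on the axial oxygen, the 2β-acetate F8. Acid chloride 26 with pyridine and DMAP acylates the equatorial 1-OH in preference to the hindered axial 9-OH and gives the 1-senecioate 2-acetate F9. Ac2O with Sc(OTf)3 (cat.) in MeCN at −20 °C acetylates the 9-OH and returns the route to 29.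

Further compounds
F1 | step 8 | tertiary allylic alcohol at C5 (mixture of C5 epimers), 1β,2β-acetonide, 9α-OSiEt3, 14-OSi(i-Pr)3 | C1C[C@H](O[Si](CC)(CC)CC)[C@@]2(CO[Si](C(C)C)(C(C)C)C(C)C)C(C1)(O)C(C)=C[C@H]3[C@@H]2OC(C)(C)O3
F2 | step 8 | 4-en-3-one (C3=O, C4=C5), 1β,2β-acetonide | C1C[C@H](O[Si](CC)(CC)CC)[C@@]2(CO[Si](C(C)C)(C(C)C)C(C)C)C(C1)=C(C)C(=O)[C@H]3[C@@H]2OC(C)(C)O3
F3 | step 8 | 3β-allylic alcohol (C4=C5) | C1C[C@H](O[Si](CC)(CC)CC)[C@@]2(CO[Si](C(C)C)(C(C)C)C(C)C)C(C1)=C(C)[C@H](O)[C@H]3[C@@H]2OC(C)(C)O3
F4 | step 8 | 3β-formate (C4=C5) | C1C[C@H](O[Si](CC)(CC)CC)[C@@]2(CO[Si](C(C)C)(C(C)C)C(C)C)C(C1)=C(C)[C@H](OC=O)[C@H]3[C@@H]2OC(C)(C)O3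
F5 | step 4 | peroxyacetate of hydroperoxide 9 | BrCCC[C@H](O[Si](CC)(CC)CC)[C@@]1(CO[Si](C(C)C)(C(C)C)C(C)C)C(=O)C(C)=CC[C@@H]1C(C)(OC)OOC(C)=O
F6 | step 4 | C1 β-acetate (ring A enone, C5=O, C3=C4) | BrCCC[C@H](O[Si](CC)(CC)CC)[C@@]1(CO[Si](C(C)C)(C(C)C)C(C)C)C(=O)C(C)=CC[C@@H]1OC(C)=O
F7 | step 15 | cyclic 1,2-orthoacetate (methoxyethylidene acetal) of triol 25 | C=C(C)[C@@H]1C[C@H](O)[C@@]2(CO[Si](C(C)C)(C(C)C)C(C)C)[C@H](C1)C(C)=C[C@H]3[C@@H]2OC(C)(OC)O3
F8 | step 15 | 2β-acetate 1β,9α-diol | C=C(C)[C@@H]1C[C@H](O)[C@@]2(CO[Si](C(C)C)(C(C)C)C(C)C)[C@H](C1)C(C)=C[C@H](OC(C)=O)[C@@H]2O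
F9 | step 15 | 1β-O-(3-methylbut-2-enoyl) 2β-acetate 9α-alcohol | C=C(C)[C@@H]1C[C@H](O)[C@@]2(CO[Si](C(C)C)(C(C)C)C(C)C)[C@H](C1)C(C)=C[C@H](OC(C)=O)[C@@H]2OC(=O)C=C(C)C
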